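**Retrosynthetic overview**
1. Target 17 ⇒ cis-1,3-diol 15 + 4-methoxybenzoyl chloride 16 (acylation of the secondary allylic OH only); 15 ⇒ β-hydroxy enone 12 (chelation-controlled 1,3-syn reduction sets C8).
2. 12 ⇒ saturated hydroxy ketone 7 (Saegusa oxidation, methyl cuprate 1,4-addition, second Saegusa oxidation install the C6 methyl and the C6=C7 alkene).
3. 7 ⇒ achiral dione 5 by the new key step: a catalytic enantioselective desymmetrizing ketone–ene cyclization that forms the C3–C3a bond and sets C3, C3a and C8a.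
4. 5 ⇒ cycloheptane-1,3-dione 1 + MeI + acrolein 3 + isopropylidene ylide.
5. Ring order: the seven-membered ring is bought; the five-membered ring is closed onto it in step 4.

**Structure check and assumptions**
- The target SMILES reads as (3R,3aS,8S,8aR)-3a-hydroxy-6,8a-dimethyl-3-(propan-2-yl)-1,2,3,3a,4,5,8,8a-octahydroazulen-8-yl 4-methoxybenzoate. The hydroazulene is cis-fused, and 8a-Me, 3a-OH, 3-iPr and 8-OAr all lie on the same face.
- Locants in the "Why" lines use the target numbering (C3 iPr, C3a OH, C6 Me, C8 ester carbon, C8a Me). The IUPAC names of the ketone intermediates number the ring the other way round (C1 iPr, C3a Me, C4 C=O, C8a O).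
- Assumption: the sense of induction of the new catalyst in step 4 cannot be known in advance. The route is written for the catalyst enantiomer that gives 6.

**Step 1**
Reactants: 1 cycloheptane-1,3-dione
Product: 2 2-methylcycloheptane-1,3-dione
Conditions: MeI (1.05 equiv), K2CO3, acetone, 50 °C
Reagents that add atoms: iodomethane, CI
Why: C-alkylation (SN2) of the β-diketone enolate; the mono-C-methyl dione is separated from minor O-methyl and 2,2-dimethyl by-products.

**Step 2**
Reactants: 2 2-methylcycloheptane-1,3-dione; 3 acrolein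
Product: 4 3-(1-methyl-2,7-dioxocycloheptyl)propanal
Conditions: Et3N (10 mol %), MeCN, 0 °C to rt
Reagents that add atoms: none
Why: Base-catalysed Michael addition of the tertiary 1,3-dione enolate to acrolein builds the quaternary carbon, which is still prochiral (Cs-symmetric dione).

**Step 3**
Reactants: 4 3-(1-methyl-2,7-dioxocycloheptyl)propanal
Product: 5 2-methyl-2-(4-methylpent-3-en-1-yl)cycloheptane-1,3-dione
Conditions: i-PrPPh3I, KHMDS, THF, −78 °C; then 4, −78 to 0 °C
Reagents that add atoms: isopropyltriphenylphosphonium iodide, CC(C)[P+](c1ccccc1)(c1ccccc1)c1ccccc1.[I-]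
Why: Wittig olefination; the non-stabilised ylide reacts with the aldehyde at −78 °C much faster than with the two hindered ketones flanking the quaternary carbon.

**Step 4**
Reactants: 5 2-methyl-2-(4-methylpent-3-en-1-yl)cycloheptane-1,3-dione
Product: 6 (1R,3aS,8aS)-8a-hydroxy-3a-methyl-1-(prop-1-en-2-yl)octahydroazulen-4(1H)-one
Conditions: IDPi Brønsted acid of the appropriate handedness (imidodiphosphorimidate from two 3,3'-bis[3,5-bis(trifluoromethyl)phenyl]-BINOL units, N-triflyl) 5 mol %, 5 Å MS, CHCl3/cyclohexane, −20 °C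
Reagents that add atoms: none
Why: Proposed new method: a catalytic enantioselective desymmetrizing type-I ketone–ene (carbonyl–ene) cyclization. The confined strong chiral acid activates one of the two enantiotopic C=O groups inside its pocket; the trisubstituted alkene attacks it 5-exo (C3–C3a bond) through a six-membered ene array that passes an allylic methyl H to the carbonyl O, with the tertiary cationic character at CMe2 paired with the counter-anion. The three-atom tether enforces cis ring fusion (8a-Me/3a-OH cis). The CMe2 terminus sits syn to O and away from the ring CH2 (isopropenyl cis to OH). The catalyst's choice of carbonyl fixes the absolute configuration at C3, C3a and C8a together. Closest known reaction types: confined-acid-catalysed asymmetric carbonyl–ene cyclization of olefinic aldehydes, the Brønsted-acid asymmetric Torgov-type desymmetrization of 2,2-disubstituted cyclopentane-1,3-diones by aryl-conjugated alkenes, and Me2AlCl-promoted racemic ketone–ene cyclizations; none uses an unactivated alkene on a cycloheptane-1,3-dione with retention of the tertiary alcohol.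

**Step 5**
Reactants: 6 (1R,3aS,8aS)-8a-hydroxy-3a-methyl-1-(prop-1-en-2-yl)octahydroazulen-4(1H)-one
Product: 7 (1R,3aS,8aS)-8a-hydroxy-3a-methyl-1-(propan-2-yl)octahydroazulen-4(1H)-one
Conditions: H2 (3 atm), RhCl(PPh3)3 (5 mol %), benzene/EtOH, rt
Reagents that add atoms: none
Why: Homogeneous (Wilkinson) hydrogenation reduces the 1,1-disubstituted alkene without double-bond migration, so the adjacent stereocentre from step 4 is untouched; ketone and tertiary alcohol are inert.

**Step 6**
Reactants: 7 (1R,3aS,8aS)-8a-hydroxy-3a-methyl-1-(propan-2-yl)octahydroazulen-4(1H)-one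
Product: 8 (1R,3aR,8aS)-3a-methyl-1-(propan-2-yl)-4,8a-bis[(trimethylsilyl)oxy]-1,2,3,3a,6,7,8,8a-octahydroazulene
Conditions: TMSOTf (2.5 equiv), Et3N (4 equiv), CH2Cl2, −78 to 0 °C
Reagents that add atoms: trimethylsilyl trifluoromethanesulfonate, C[Si](C)(C)OS(=O)(=O)C(F)(F)F
Why: Silyl triflate/amine silylation gives the only possible silyl enol ether (the other α-carbon is quaternary) and caps the tertiary alcohol in the same operation.

**Step 7**
Reactants: 8 (1R,3aR,8aS)-3a-methyl-1-(propan-2-yl)-4,8a-bis[(trimethylsilyl)oxy]-1,2,3,3a,6,7,8,8a-octahydroazulene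
Product: 9 (1R,3aS,8aS)-3a-methyl-1-(propan-2-yl)-8a-[(trimethylsilyl)oxy]-2,3,3a,7,8,8a-hexahydroazulen-4(1H)-one
Conditions: Pd(OAc)2 (1.05 equiv), MeCN, rt
Reagents that add atoms: none
Why: Saegusa–Ito oxidation (Pd(II) enolate, then β-hydride elimination) gives the cycloheptenone with regiochemistry fixed by the enol ether.

**Step 8**
Reactants: 9 (1R,3aS,8aS)-3a-methyl-1-(propan-2-yl)-8a-[(trimethylsilyl)oxy]-2,3,3a,7,8,8a-hexahydroazulen-4(1H)-one
Product: 10 (1R,3aR,6RS,8aS)-3a,6-dimethyl-1-(propan-2-yl)-4,8a-bis[(trimethylsilyl)oxy]-1,2,3,3a,6,7,8,8a-octahydroazulene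
Conditions: MeLi (4 equiv), CuI (2 equiv), Et2O, 0 °C; then TMSCl (3 equiv) and 9, THF, −78 °C
Reagents that add atoms: methyllithium (used as Me2CuLi), [Li]C; chlorotrimethylsilane, C[Si](C)(C)Cl
Why: TMSCl-accelerated Gilman cuprate 1,4-addition with in situ O-silylation of the enolate places the methyl on C6; the new C6 centre is an inconsequential mixture, destroyed in step 9.

**Step 9**
Reactants: 10 (1R,3aR,6RS,8aS)-3a,6-dimethyl-1-(propan-2-yl)-4,8a-bis[(trimethylsilyl)oxy]-1,2,3,3a,6,7,8,8a-octahydroazulene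
Product: 11 (1R,3aS,8aS)-3a,6-dimethyl-1-(propan-2-yl)-8a-[(trimethylsilyl)oxy]-2,3,3a,7,8,8a-hexahydroazulen-4(1H)-one
Conditions: Pd(OAc)2 (1.1 equiv), MeCN, 40 °C
Reagents that add atoms: none
Why: Second Saegusa–Ito oxidation; β-hydride elimination of the tertiary C6–H gives the β-methyl enone, which carries the trisubstituted alkene of the target.

**Step 10**
Reactants: 11 (1R,3aS,8aS)-3a,6-dimethyl-1-(propan-2-yl)-8a-[(trimethylsilyl)oxy]-2,3,3a,7,8,8a-hexahydroazulen-4(1H)-one
Product: 12 (1R,3aS,8aS)-8a-hydroxy-3a,6-dimethyl-1-(propan-2-yl)-2,3,3a,7,8,8a-hexahydroazulen-4(1H)-one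
Conditions: HF·pyridine, THF, 0 °C
Reagents that add atoms: none
Why: Fluoride cleavage of the tertiary TMS ether (Si–F bond formation); the β-hydroxy ketone has a quaternary α-carbon, so it cannot eliminate.

**Step 11**
Reactants: 12 (1R,3aS,8aS)-8a-hydroxy-3a,6-dimethyl-1-(propan-2-yl)-2,3,3a,7,8,8a-hexahydroazulen-4(1H)-one
Product: 15 (3R,3aS,8S,8aR)-6,8a-dimethyl-3-(propan-2-yl)-1,2,3,3a,4,5,8,8a-octahydroazulene-3a,8-diol, via diethylboron chelate 13 (not isolated), via cyclic diethylborate 14 (not isolated)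
Conditions: Et2BOMe (1.1 equiv), THF/MeOH 4:1, −78 °C, 30 min; NaBH4, −78 °C; then MeOH co-evaporation
Reagents that add atoms: none
Why: Narasaka–Prasad 1,3-syn reduction; boron bridges the 3a-oxygen and the carbonyl oxygen on the face of the angular substituents, and external hydride adds 1,2 to C8 from the opposite face (also anti to the angular methyl), so the new C8–O bond is cis to C3a–O (8S).

**Step 12**
Reactants: 15 (3R,3aS,8S,8aR)-6,8a-dimethyl-3-(propan-2-yl)-1,2,3,3a,4,5,8,8a-octahydroazulene-3a,8-diol; 16 4-methoxybenzoyl chloride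
Product: 17 (3R,3aS,8S,8aR)-3a-hydroxy-6,8a-dimethyl-3-(propan-2-yl)-1,2,3,3a,4,5,8,8a-octahydroazulen-8-yl 4-methoxybenzoate
Conditions: DMAP (0.3 equiv), Et3N (2 equiv), CH2Cl2, 0 °C to rt
Reagents that add atoms: none
Why: DMAP-catalysed acylation (nucleophilic catalysis) of the secondary allylic alcohol with retention at C8; the tertiary 3a-OH is too hindered to react.

**Compound list**
1 | cycloheptane-1,3-dione | O=C1CCCCC(=O)C1 | starting material
2 | 2-methylcycloheptane-1,3-dione | CC1C(=O)CCCCC1=O | intermediate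
3 | acrolein (prop-2-enal) | C=CC=O | starting material
4 | 3-(1-methyl-2,7-dioxocycloheptyl)propanal | O=CCCC1(C)C(=O)CCCCC1=O | intermediate
5 | 2-methyl-2-(4-methylpent-3-en-1-yl)cycloheptane-1,3-dione | CC(C)=CCCC1(C)C(=O)CCCCC1=O | intermediate
6 | (1R,3aS,8aS)-8a-hydroxy-3a-methyl-1-(prop-1-en-2-yl)octahydroazulen-4(1H)-one (cis-fused; Me, OH, isopropenyl all cis) | O=C1CCCC[C@]2(O)[C@@H](C(C)=C)CC[C@]12C | intermediate
7 | (1R,3aS,8aS)-8a-hydroxy-3a-methyl-1-(propan-2-yl)octahydroazulen-4(1H)-one | O=C1CCCC[C@]2(O)[C@@H](C(C)C)CC[C@]12C | intermediate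
8 | (1R,3aR,8aS)-3a-methyl-1-(propan-2-yl)-4,8a-bis[(trimethylsilyl)oxy]-1,2,3,3a,6,7,8,8a-octahydroazulene | C[Si](C)(C)OC1=CCCC[C@]2(O[Si](C)(C)C)[C@@H](C(C)C)CC[C@]12C | intermediate
9 | (1R,3aS,8aS)-3a-methyl-1-(propan-2-yl)-8a-[(trimethylsilyl)oxy]-2,3,3a,7,8,8a-hexahydroazulen-4(1H)-one | O=C1C=CCC[C@]2(O[Si](C)(C)C)[C@@H](C(C)C)CC[C@]12C | intermediate
10 | (1R,3aR,6RS,8aS)-3a,6-dimethyl-1-(propan-2-yl)-4,8a-bis[(trimethylsilyl)oxy]-1,2,3,3a,6,7,8,8a-octahydroazulene (C6 epimer mixture) | C[Si](C)(C)OC1=CC(C)CC[C@]2(O[Si](C)(C)C)[C@@H](C(C)C)CC[C@]12C | intermediate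
11 | (1R,3aS,8aS)-3a,6-dimethyl-1-(propan-2-yl)-8a-[(trimethylsilyl)oxy]-2,3,3a,7,8,8a-hexahydroazulen-4(1H)-one | O=C1C=C(C)CC[C@]2(O[Si](C)(C)C)[C@@H](C(C)C)CC[C@]12C | intermediate
12 | (1R,3aS,8aS)-8a-hydroxy-3a,6-dimethyl-1-(propan-2-yl)-2,3,3a,7,8,8a-hexahydroazulen-4(1H)-one | O=C1C=C(C)CC[C@]2(O)[C@@H](C(C)C)CC[C@]12C | intermediate
13 | (1R,3aS,8aS)-8a-[(diethylboranyl)oxy]-3a,6-dimethyl-1-(propan-2-yl)-2,3,3a,7,8,8a-hexahydroazulen-4(1H)-one (boron chelated by the C4 carbonyl) | O=C1C=C(C)CC[C@]2(OB(CC)CC)[C@@H](C(C)C)CC[C@]12C | intermediate (not isolated)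
14 | sodium cyclic diethylborate of diol 15 (2,2-diethyl-1,3,2-dioxaborinan-2-uide bridging O3a and O8) | CC[B-]1(CC)O[C@H]2C=C(C)CC[C@]3(O1)[C@@H](C(C)C)CC[C@]23C.[Na+] | intermediate (not isolated)
15 | (3R,3aS,8S,8aR)-6,8a-dimethyl-3-(propan-2-yl)-1,2,3,3a,4,5,8,8a-octahydroazulene-3a,8-diol | O[C@H]1C=C(C)CC[C@]2(O)[C@@H](C(C)C)CC[C@]12C | intermediate
16 | 4-methoxybenzoyl chloride | COc1ccc(cc1)C(Cl)=O | starting material
17 | (3R,3aS,8S,8aR)-3a-hydroxy-6,8a-dimethyl-3-(propan-2-yl)-1,2,3,3a,4,5,8,8a-octahydroazulen-8-yl 4-methoxybenzoate | COc1ccc(C(=O)O[C@H]2C=C(C)CC[C@]3(O)[C@@H](C(C)C)CC[C@]23C)cc1 | target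

**Totals**
Total step count: 12. Longest linear sequence: 12 steps (1 to 17).

**Three steps most likely to fail, each with a fallback**

Step 4 (the proposed new desymmetrizing ketone–ene cyclization). Possible failures: the unactivated ketone is too unreactive, the tertiary alcohol dehydrates under the acid, enantioselectivity is low, or the isopropenyl epimer forms. The fallback uses known chemistry, sets out from 5 and comes back at 6. Asymmetric transfer hydrogenation of dione 5 (RuCl[(R,R)-TsDPEN](p-cymene) or its antipode, HCO2H/Et3N) reduces one enantiotopic carbonyl and gives (2R,3R)-3-hydroxy-2-methyl-2-(4-methylpent-3-en-1-yl)cycloheptan-1-one F1, with the quaternary centre now fixed. A Me2AlCl-promoted type-I ketone–ene cyclization (2.5 equiv, CH2Cl2, −78 to 0 °C) on the remaining ketone closes the cis-fused cyclopentane to give (3R,3aS,8R,8aR)-8a-methyl-3-(prop-1-en-2-yl)octahydroazulene-3a,8(1H)-diol F2. Dess–Martin oxidation of its secondary alcohol (the tertiary one is inert) returns to 6.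

Step 11 (facial selectivity of the C8 reduction). If the chelate does not form on the hindered tertiary alcohol, or hydride adds from the other face, the 8-epimer results. The fallback inverts at the esterification stage instead; it sets out from 12 and comes back at 17. Directed reduction of 12 with Me4NBH(OAc)3 (MeCN/AcOH, −30 °C) delivers hydride intramolecularly from the 3a-oxygen face and gives the trans-diol (3R,3aS,8R,8aR)-6,8a-dimethyl-3-(propan-2-yl)-1,2,3,3a,4,5,8,8a-octahydroazulene-3a,8-diol F3. Mitsunobu esterification (PPh3, DIAD, 4-methoxybenzoic acid, toluene, 0 °C to rt) then forms the ester with inversion at C8 and gives target 17 directly. The same Mitsunobu step salvages any 8-epimer formed in step 11.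

Step 3 (Wittig on the base-sensitive triketo-aldehyde 4). The basic ylide may enolize the aldehyde and trigger intramolecular aldol or retro-Claisen reactions. The fallback replaces the Michael/Wittig pair by direct C-alkylation through a hydrazone; it sets out from 2 and comes back at 5. Condensation of 2 with N,N-dimethylhydrazine (cat. TsOH, benzene, Dean–Stark) gives 3-(2,2-dimethylhydrazinylidene)-2-methylcycloheptan-1-one F4. Deprotonation with KH (THF, 0 °C) and C-alkylation with 5-iodo-2-methylpent-2-ene gives 3-(2,2-dimethylhydrazinylidene)-2-methyl-2-(4-methylpent-3-en-1-yl)cycloheptan-1-one F5. Hydrolysis of the hydrazone (aq. Cu(OAc)2, THF) gives 5.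

**Further compounds**
F1 | step 4 | (2R,3R)-3-hydroxy-2-methyl-2-(4-methylpent-3-en-1-yl)cycloheptan-1-one | O=C1CCCC[C@@H](O)[C@@]1(C)CCC=C(C)C
F2 | step 4 | (3R,3aS,8R,8aR)-8a-methyl-3-(prop-1-en-2-yl)octahydroazulene-3a,8(1H)-diol | O[C@@H]1CCCC[C@]2(O)[C@@H](C(C)=C)CC[C@]12C
F3 | step 11 | (3R,3aS,8R,8aR)-6,8a-dimethyl-3-(propan-2-yl)-1,2,3,3a,4,5,8,8a-octahydroazulene-3a,8-diol | O[C@@H]1C=C(C)CC[C@]2(O)[C@@H](C(C)C)CC[C@]12C
F4 | step 3 | 3-(2,2-dimethylhydrazinylidene)-2-methylcycloheptan-1-one | CN(C)N=C1CCCCC(=O)C1C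
F5 | step 3 | 3-(2,2-dimethylhydrazinylidene)-2-methyl-2-(4-methylpent-3-en-1-yl)cycloheptan-1-one | CN(C)N=C1CCCCC(=O)C1(C)CCC=C(C)C
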